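## Retrosynthetic overview

1. Ring A is the epoxycyclohexane, numbered here C1 (C–CH3, epoxide), C2 (epoxide CH), C3 (CH bearing the CH2 linker), C4 (CH bearing isopropenyl), C5, C6; ring B is the bromohydrin cyclohexane.
2. The target comes from reagent-controlled epoxidation of the C1=C2 alkene (step 11), after Wittig methylenation of a linker ketone (step 10) and removal of a temporary vinylic bromine on C2 (step 9).
3. Key disconnection (step 8): the C3–CH2 bond and ring A itself. Ring A arises from the five-membered ring C1, C3, C4, C5, C6 of a 6,6-dibromobicyclo[3.1.0]hexane whose CBr2 carbon becomes C2 (ring expansion by one carbon, cyclopropyl-to-allyl opening); the C1–C2–C3 allyl cation is captured at C3 by the silyl enol ether of the ring B methyl ketone.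
4. Enabling feature: in ring A, C2 lies between the methyl-bearing C1 and the branching carbon C3, so C1–C2–C3 is an allyl unit whose central carbon can be inserted as a carbene carbon into a C1=C3 cyclopentene bond; the adjacent C4 stereocenter (isopropenyl) steers the nucleophile to the trans face of C3.
5. Fragments and ring order: ring B is taken from (1S,2S,4R)-limonene-1,2-diol (steps 4–7); the cyclopentene comes from cyclopentenone (steps 1–2), the cyclopropane is added in step 3, ring A forms in step 8, the oxirane in step 11.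

Key step: step 8

Remark on the chemistry: the ligand enantiomer in step 1 is chosen to be the one that gives the 3S adduct.

## Route

Step 1
Reactants: 1 cyclopent-2-en-1-one; 2 prop-1-en-2-ylmagnesium bromide
Product: 4 (3S)-3-(prop-1-en-2-yl)cyclopent-1-en-1-yl trifluoromethanesulfonate, via bromomagnesium enolate 3 (not isolated)
Conditions: CuBr·SMe2 (5 mol %), 1-[2-(diphenylphosphino)ferrocenyl]ethyldicyclohexylphosphine (Josiphos, 6 mol %; enantiomer chosen for the configuration of 4), t-BuOMe, −78 °C; then N-(5-chloropyridin-2-yl)bis(trifluoromethanesulfonyl)imide, THF, −78 to 0 °C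
Reagents that add atoms: N-(5-chloropyridin-2-yl)bis(trifluoromethanesulfonyl)imide, Clc1ccc(nc1)N(S(=O)(=O)C(F)(F)F)S(=O)(=O)C(F)(F)F
Why: Copper-catalysed asymmetric conjugate addition of the Grignard reagent sets ring A C4 under ligand control and gives the enolate regiospecifically, so that O-triflation fixes the double bond between the future C1 and C3.

Step 2
Reactants: 4 (3S)-3-(prop-1-en-2-yl)cyclopent-1-en-1-yl trifluoromethanesulfonate
Product: 5 (3S)-1-methyl-3-(prop-1-en-2-yl)cyclopent-1-ene
Conditions: MeMgBr, Fe(acac)3 (5 mol %), THF/N-methylpyrrolidone, −30 to 0 °C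
Reagents that add atoms: methylmagnesium bromide, C[Mg]Br
Why: Iron-catalysed Kumada-type cross-coupling of an alkenyl triflate with a methyl Grignard reagent puts the C1 methyl group in place without moving the double bond or touching C4.

Step 3
Reactants: 5 (3S)-1-methyl-3-(prop-1-en-2-yl)cyclopent-1-ene
Product: 6 (1S,4S,5R)-6,6-dibromo-1-methyl-4-(prop-1-en-2-yl)bicyclo[3.1.0]hexane
Conditions: CHBr3 (1.0 equiv), KOtBu, pentane, −30 to 0 °C; crude 6 kept cold and used at once
Reagents that add atoms: bromoform, BrC(Br)Br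
Why: Cheletropic [2+1] addition of electrophilic dibromocarbene should favour the more nucleophilic trisubstituted ring alkene over the 1,1-disubstituted isopropenyl group and occur anti to the C4 substituent; the two new centers are erased again in step 8.

Step 4
Reactants: 7 (1S,2S,4R)-1-methyl-4-(prop-1-en-2-yl)cyclohexane-1,2-diol
Product: 9 1-[(1R,3S,4S)-3,4-dihydroxy-4-methylcyclohexyl]ethan-1-one, via ozonide 8 (not isolated)
Conditions: O3, CH2Cl2, −78 °C; then Me2S, −78 °C to rt
Reagents that add atoms: ozone, [O-][O+]=O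
Why: Ozonolysis with reductive work-up cleaves the only alkene to the methyl ketone that later supplies the linker CH2 and the carbon of the exocyclic methylene; no stereocenter is involved.

Step 5
Reactants: 9 1-[(1R,3S,4S)-3,4-dihydroxy-4-methylcyclohexyl]ethan-1-one
Product: 11 (3aS,6R,7aS)-6-acetyl-3a-methylhexahydro-1,3,2-benzodioxathiole 2,2-dioxide, via cyclic sulfite 10 (not isolated)
Conditions: SOCl2, Et3N, CH2Cl2, 0 °C; then RuCl3 (1 mol %), NaIO4, MeCN/H2O, 0 °C
Reagents that add atoms: thionyl chloride, O=S(Cl)Cl; sodium periodate, [Na+].[O-]I(=O)(=O)=O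
Why: Two-stage cyclic sulfate formation (sulfite, then ruthenium-catalysed oxidation) activates the secondary C–O bond and ties up the tertiary oxygen; the trans-diol bridges through its diequatorial chair and no alkene is present that the oxidant could attack.

Step 6
Reactants: 11 (3aS,6R,7aS)-6-acetyl-3a-methylhexahydro-1,3,2-benzodioxathiole 2,2-dioxide
Product: 13 1-[(1R,3R,4S)-3-bromo-4-hydroxy-4-methylcyclohexyl]ethan-1-one, via lithium bromo sulfate 12 (not isolated)
Conditions: LiBr, THF, 40 °C; then H2SO4 (cat.), H2O (1 equiv), THF, rt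
Reagents that add atoms: lithium bromide, [Li+].[Br-]
Why: SN2 opening of the cyclic sulfate by bromide at the secondary carbon inverts that center and places Br cis to the tertiary oxygen, and acid hydrolysis of the tertiary sulfate monoester by S–O cleavage keeps the carbinol configuration, which gives the cis-bromohydrin of ring B.

Step 7
Reactants: 13 1-[(1R,3R,4S)-3-bromo-4-hydroxy-4-methylcyclohexyl]ethan-1-one
Product: 14 trimethyl({1-[(1R,3R,4S)-3-bromo-4-methyl-4-(trimethylsilyloxy)cyclohexyl]ethenyl}oxy)silane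
Conditions: Me3SiCl (4 equiv), LiN(i-Pr)2 (2.4 equiv), THF, −78 °C (in situ quench); pentane, filtration
Reagents that add atoms: chlorotrimethylsilane, C[Si](C)(C)Cl
Why: Kinetic deprotonation at the methyl group under in situ silylation gives the terminal silyl enol ether, and the tertiary hydroxyl is silylated in the same operation, which keeps it from acting as a nucleophile or as an alkoxide in the next steps.

Step 8
Reactants: 6 (1S,4S,5R)-6,6-dibromo-1-methyl-4-(prop-1-en-2-yl)bicyclo[3.1.0]hexane; 14 trimethyl({1-[(1R,3R,4S)-3-bromo-4-methyl-4-(trimethylsilyloxy)cyclohexyl]ethenyl}oxy)silane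
Product: 16 2-[(1R,6S)-2-bromo-3-methyl-6-(prop-1-en-2-yl)cyclohex-2-en-1-yl]-1-[(1R,3R,4S)-3-bromo-4-methyl-4-(trimethylsilyloxy)cyclohexyl]ethan-1-one, via allyl cation 15 (not isolated)
Conditions: 6 (1.3 equiv), 14 (1.0 equiv), AgBF4 (1.3 equiv), 2,6-di-tert-butyl-4-methylpyridine (0.3 equiv), CH2Cl2, −78 to −40 °C, dark
Reagents that add atoms: none
Why: Proposed new method: monovalent silver pulls off the endo bromide of 6 while the C1–C5 bond of the bicycle (the C1–C3 bond of the future ring A) opens in a disrotatory two-electron electrocyclic cyclopropyl-to-allyl process, so that the five-membered carbocycle takes up the CBr2 carbon and becomes the six-membered 2-bromoallyl cation 15, which is attacked at C3 by the terminal carbon of silyl enol ether 14 and then loses the silyl group to BF4−; the closest known reaction types are the silver-promoted ring expansion of 6,6-dibromobicyclo[3.1.0]hexanes with capture of the cation by oxygen or nitrogen nucleophiles and the SN1 alkylation of silyl enol ethers with allylic halides under silver or Lewis acid activation. Ring A is formed not by closing a new ring bond but by cleaving the zero-atom bridge of the bicycle, a ring expansion of the cyclopentane by one carbon. The new stereocenter C3 is controlled by the adjacent C4 isopropenyl group, the nucleophile entering the half-chair cation on the opposite face to give the 3,4-trans pair. Regioselectivity for C3 over C1 is needed and should follow from the tertiary, more hindered nature of C1 and from formation of the tetrasubstituted bromoalkene; chemoselectivity of silver for the strained gem-dibromide over the secondary bromide of ring B is needed and should follow from the low temperature and the far higher ionisation rate of the cyclopropyl bromide. The bromine that stays on C2 is a temporary activating group and is removed in step 9.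

Step 9
Reactants: 16 2-[(1R,6S)-2-bromo-3-methyl-6-(prop-1-en-2-yl)cyclohex-2-en-1-yl]-1-[(1R,3R,4S)-3-bromo-4-methyl-4-(trimethylsilyloxy)cyclohexyl]ethan-1-one
Product: 17 2-[(1S,6S)-3-methyl-6-(prop-1-en-2-yl)cyclohex-2-en-1-yl]-1-[(1R,3R,4S)-3-bromo-4-methyl-4-(trimethylsilyloxy)cyclohexyl]ethan-1-one
Conditions: Pd(OAc)2 (10 mol %), PPh3 (20 mol %), HCO2H, Et3N, DMF, 60 °C
Reagents that add atoms: none
Why: Palladium-catalysed formate reduction removes the vinylic bromine from C2 (oxidative addition of zerovalent palladium to the C(sp2)–Br bond, decarboxylation of formate, C–H reductive elimination), while the unactivated secondary bromide of ring B should not undergo oxidative addition under these conditions.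

Step 10
Reactants: 17 2-[(1S,6S)-3-methyl-6-(prop-1-en-2-yl)cyclohex-2-en-1-yl]-1-[(1R,3R,4S)-3-bromo-4-methyl-4-(trimethylsilyloxy)cyclohexyl]ethan-1-one
Product: 19 (1S,2R,4R)-2-bromo-1-methyl-4-{3-[(1S,6S)-3-methyl-6-(prop-1-en-2-yl)cyclohex-2-en-1-yl]prop-1-en-2-yl}cyclohexan-1-ol, via silyl ether 18 (not isolated)
Conditions: Ph3PCH3Br, KN(SiMe3)2, THF, 0 °C to rt; then HCl (1 M), THF, 0 °C
Reagents that add atoms: methyltriphenylphosphonium bromide, C[P+](c1ccccc1)(c1ccccc1)c1ccccc1.[Br-]
Why: Wittig methylenation turns the linker ketone into the 1,1-disubstituted alkene and dilute acid then removes the tertiary trimethylsilyl ether; the ring B carbon next to the ketone already holds its substituent in the favoured equatorial position, so enolisation should not change it.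

Step 11
Reactants: 19 (1S,2R,4R)-2-bromo-1-methyl-4-{3-[(1S,6S)-3-methyl-6-(prop-1-en-2-yl)cyclohex-2-en-1-yl]prop-1-en-2-yl}cyclohexan-1-ol
Product: 20 (1S,2R,4R)-2-bromo-1-methyl-4-{3-[(1R,2R,3S,6S)-6-methyl-3-(prop-1-en-2-yl)-7-oxabicyclo[4.1.0]heptan-2-yl]prop-1-en-2-yl}cyclohexan-1-ol
Conditions: 1,2:4,5-di-O-isopropylidene-β-D-erythro-2,3-hexodiulo-2,6-pyranose (30 mol %), 2KHSO5·KHSO4·K2SO4, K2CO3, Bu4NHSO4, MeCN/dimethoxymethane/aqueous Na2B4O7 buffer (pH 10.5), 0 °C
Reagents that add atoms: potassium peroxymonosulfate, [K+].[O-]S(=O)(=O)OO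
Why: Shi epoxidation: the chiral dioxirane formed from the D-fructose-derived ketone should oxidise the electron-rich trisubstituted C1=C2 alkene in preference to the two 1,1-disubstituted alkenes and, through its spiro transition state, deliver oxygen to the face on which the C3 side chain lies (the same sense that gives (R,R)-epoxides from 1-arylcyclohexenes), which sets C1 (S) and C2 (R) trans to the C4 isopropenyl group.

## Compound list

1 | cyclopent-2-en-1-one | O=C1C=CCC1 | starting material
2 | prop-1-en-2-ylmagnesium bromide | C=C(C)[Mg]Br | starting material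
3 | bromomagnesium (3S)-3-(prop-1-en-2-yl)cyclopent-1-en-1-olate | Br[Mg]OC1=C[C@@H](C(C)=C)CC1 | intermediate
4 | (3S)-3-(prop-1-en-2-yl)cyclopent-1-en-1-yl trifluoromethanesulfonate | FC(F)(F)S(=O)(=O)OC1=C[C@@H](C(C)=C)CC1 | intermediate
5 | (3S)-1-methyl-3-(prop-1-en-2-yl)cyclopent-1-ene | CC1=C[C@@H](C(C)=C)CC1 | intermediate
6 | (1S,4S,5R)-6,6-dibromo-1-methyl-4-(prop-1-en-2-yl)bicyclo[3.1.0]hexane | C[C@]12CC[C@H](C(C)=C)[C@H]1C2(Br)Br | intermediate
7 | (1S,2S,4R)-1-methyl-4-(prop-1-en-2-yl)cyclohexane-1,2-diol (limonene-1,2-diol) | C=C(C)[C@@H]1CC[C@](C)(O)[C@@H](O)C1 | starting material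
8 | 3-[(1R,3S,4S)-3,4-dihydroxy-4-methylcyclohexyl]-3-methyl-1,2,4-trioxolane (ozonide) | CC1(OCOO1)[C@@H]1CC[C@](C)(O)[C@@H](O)C1 | intermediate
9 | 1-[(1R,3S,4S)-3,4-dihydroxy-4-methylcyclohexyl]ethan-1-one | CC(=O)[C@@H]1CC[C@](C)(O)[C@@H](O)C1 | intermediate
10 | (3aS,6R,7aS)-6-acetyl-3a-methylhexahydro-1,3,2-benzodioxathiole 2-oxide (cyclic sulfite) | CC(=O)[C@@H]1CC[C@]2(C)OS(=O)O[C@H]2C1 | intermediate
11 | (3aS,6R,7aS)-6-acetyl-3a-methylhexahydro-1,3,2-benzodioxathiole 2,2-dioxide (cyclic sulfate) | CC(=O)[C@@H]1CC[C@]2(C)OS(=O)(=O)O[C@H]2C1 | intermediate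
12 | lithium (1S,2R,4R)-4-acetyl-2-bromo-1-methylcyclohexyl sulfate | CC(=O)[C@@H]1CC[C@](C)(OS(=O)(=O)[O-])[C@H](Br)C1.[Li+] | intermediate
13 | 1-[(1R,3R,4S)-3-bromo-4-hydroxy-4-methylcyclohexyl]ethan-1-one | CC(=O)[C@@H]1CC[C@](C)(O)[C@H](Br)C1 | intermediate
14 | trimethyl({1-[(1R,3R,4S)-3-bromo-4-methyl-4-(trimethylsilyloxy)cyclohexyl]ethenyl}oxy)silane | C=C(O[Si](C)(C)C)[C@@H]1CC[C@](C)(O[Si](C)(C)C)[C@H](Br)C1 | intermediate
15 | 2-bromo-3-methyl-6-(prop-1-en-2-yl)cyclohex-2-en-1-ylium tetrafluoroborate (C6 configured as C4 of 6) | CC1=C(Br)[CH+][C@@H](C(C)=C)CC1.F[B-](F)(F)F | intermediate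
16 | 2-[(1R,6S)-2-bromo-3-methyl-6-(prop-1-en-2-yl)cyclohex-2-en-1-yl]-1-[(1R,3R,4S)-3-bromo-4-methyl-4-(trimethylsilyloxy)cyclohexyl]ethan-1-one | O=C(C[C@@H]1[C@@H](C(C)=C)CCC(C)=C1Br)[C@@H]1CC[C@](C)(O[Si](C)(C)C)[C@H](Br)C1 | intermediate
17 | 2-[(1S,6S)-3-methyl-6-(prop-1-en-2-yl)cyclohex-2-en-1-yl]-1-[(1R,3R,4S)-3-bromo-4-methyl-4-(trimethylsilyloxy)cyclohexyl]ethan-1-one | O=C(C[C@@H]1[C@@H](C(C)=C)CCC(C)=C1)[C@@H]1CC[C@](C)(O[Si](C)(C)C)[C@H](Br)C1 | intermediate
18 | trimethyl{[(1S,2R,4R)-2-bromo-1-methyl-4-{3-[(1S,6S)-3-methyl-6-(prop-1-en-2-yl)cyclohex-2-en-1-yl]prop-1-en-2-yl}cyclohexyl]oxy}silane | C=C(C[C@@H]1[C@@H](C(C)=C)CCC(C)=C1)[C@@H]1CC[C@](C)(O[Si](C)(C)C)[C@H](Br)C1 | intermediate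
19 | (1S,2R,4R)-2-bromo-1-methyl-4-{3-[(1S,6S)-3-methyl-6-(prop-1-en-2-yl)cyclohex-2-en-1-yl]prop-1-en-2-yl}cyclohexan-1-ol | C=C(C[C@@H]1[C@@H](C(C)=C)CCC(C)=C1)[C@@H]1CC[C@](C)(O)[C@H](Br)C1 | intermediate
20 | (1S,2R,4R)-2-bromo-1-methyl-4-{3-[(1R,2R,3S,6S)-6-methyl-3-(prop-1-en-2-yl)-7-oxabicyclo[4.1.0]heptan-2-yl]prop-1-en-2-yl}cyclohexan-1-ol | C=C(C[C@@H]1[C@@H](C(=C)C)CC[C@]2(C)O[C@H]12)[C@@H]1CC[C@](C)(O)[C@H](Br)C1 | target

## Step count and risks

Total step count: 11. Longest linear sequence: 8 steps (7 to 20 through steps 4–11); the ring A branch (1 to 6) has 3 steps before the union.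

Steps most likely to fail:

1. Step 8 (Proposed new method). What may go wrong: the allyl cation loses a proton to a bromodiene or is captured at its tertiary terminus faster than the C–C bond forms at C3, and silver also ionises the secondary bromide of ring B. Fallback with known chemistry, from 6 back to 16: 6 is warmed in CH2Cl2 without silver, which should bring about the known thermal cyclopropyl-to-allyl rearrangement of dibromobicyclo[3.1.0]hexanes and give the allylic bromide (3R,4R)-2,3-dibromo-1-methyl-4-(prop-1-en-2-yl)cyclohex-1-ene F1. F1 is then used to alkylate silyl enol ether 14 under ZnBr2 catalysis in CH2Cl2 (Lewis acid SN1 alkylation of silyl enol ethers with allylic halides), which should give 16 with ring expansion and C–C bond formation in separate operations and no silver in contact with ring B.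

2. Step 3. What may go wrong: the carbene adds to the isopropenyl group or to both alkenes, and the strained adduct ionises during handling. Fallback, from 1 and 2 back to 16: enolate 3 is quenched with Me3SiCl instead of the triflating agent to give trimethyl{[(3S)-3-(prop-1-en-2-yl)cyclopent-1-en-1-yl]oxy}silane F2, whose enol ether double bond should outcompete the isopropenyl group for dibromocarbene (CHBr3, KOtBu). The adduct 6,6-dibromo-4-(prop-1-en-2-yl)-1-(trimethylsilyloxy)bicyclo[3.1.0]hexane F3 should open on warming to (4S)-2-bromo-4-(prop-1-en-2-yl)cyclohex-2-en-1-one F4 (the known one-carbon ring enlargement of silyl enol ethers). MeLi/CeCl3 then gives the tertiary allylic alcohol (4S)-2-bromo-1-methyl-4-(prop-1-en-2-yl)cyclohex-2-en-1-ol F5, and BF3·OEt2 in CH2Cl2 at −78 °C ionises F5 to the same allyl cation, which 14 should capture to give 16.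

3. Step 11. What may go wrong: oxygen transfer to the wrong face if the weak substrate bias (attack anti to the C3 side chain) opposes the catalyst, and competing oxidation of the 1,1-disubstituted alkenes. Fallback, from 17 back to 20: 17 is desilylated (HCl, THF) to 1-[(1R,3R,4S)-3-bromo-4-hydroxy-4-methylcyclohexyl]-2-[(1S,6S)-3-methyl-6-(prop-1-en-2-yl)cyclohex-2-en-1-yl]ethan-1-one F6. N-iodosuccinimide in wet THF should then add iodine to C1 from the face opposite to the side chain while the ketone oxygen, held on the side-chain face, closes onto C2, giving the cis-fused iodo hemiketal (1S,2R,4R)-2-bromo-4-[2-hydroxy-7-iodo-7-methyl-4-(prop-1-en-2-yl)octahydro-1-benzofuran-2-yl]-1-methylcyclohexan-1-ol F7 (carbonyl participation in iodohydroxylation). K2CO3 in MeOH opens the hemiketal, and the C2 alkoxide displaces the anti tertiary iodide to give 1-[(1R,3R,4S)-3-bromo-4-hydroxy-4-methylcyclohexyl]-2-[(1R,2R,3S,6S)-6-methyl-3-(prop-1-en-2-yl)-7-oxabicyclo[4.1.0]heptan-2-yl]ethan-1-one F8, with the epoxide on the side-chain face by substrate control. Methylenation of F8 with Cp2TiMe2 (toluene, 65 °C) should give 20.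

Further compounds
F1 | step 8 | (3R,4R)-2,3-dibromo-1-methyl-4-(prop-1-en-2-yl)cyclohex-1-ene | CC1=C(Br)[C@H](Br)[C@@H](C(C)=C)CC1
F2 | step 3 | trimethyl{[(3S)-3-(prop-1-en-2-yl)cyclopent-1-en-1-yl]oxy}silane | C[Si](C)(C)OC1=C[C@@H](C(C)=C)CC1
F3 | step 3 | 6,6-dibromo-4-(prop-1-en-2-yl)-1-(trimethylsilyloxy)bicyclo[3.1.0]hexane (cyclopropane anti to isopropenyl) | C[Si](C)(C)O[C@]12CC[C@H](C(C)=C)[C@H]1C2(Br)Br
F4 | step 3 | (4S)-2-bromo-4-(prop-1-en-2-yl)cyclohex-2-en-1-one | O=C1CC[C@H](C(C)=C)C=C1Br
F5 | step 3 | (4S)-2-bromo-1-methyl-4-(prop-1-en-2-yl)cyclohex-2-en-1-ol (both C1 epimers) | CC1(O)CC[C@H](C(C)=C)C=C1Br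
F6 | step 11 | 1-[(1R,3R,4S)-3-bromo-4-hydroxy-4-methylcyclohexyl]-2-[(1S,6S)-3-methyl-6-(prop-1-en-2-yl)cyclohex-2-en-1-yl]ethan-1-one | O=C(C[C@@H]1[C@@H](C(C)=C)CCC(C)=C1)[C@@H]1CC[C@](C)(O)[C@H](Br)C1
F7 | step 11 | (1S,2R,4R)-2-bromo-4-[2-hydroxy-7-iodo-7-methyl-4-(prop-1-en-2-yl)octahydro-1-benzofuran-2-yl]-1-methylcyclohexan-1-ol (cis-fused, iodine trans to the ring oxygen) | OC1(C[C@@H]2[C@@H](C(C)=C)CC[C@@](C)(I)[C@@H]2O1)[C@@H]1CC[C@](C)(O)[C@H](Br)C1
F8 | step 11 | 1-[(1R,3R,4S)-3-bromo-4-hydroxy-4-methylcyclohexyl]-2-[(1R,2R,3S,6S)-6-methyl-3-(prop-1-en-2-yl)-7-oxabicyclo[4.1.0]heptan-2-yl]ethan-1-one | O=C(C[C@@H]1[C@@H](C(C)=C)CC[C@]2(C)O[C@H]12)[C@@H]1CC[C@](C)(O)[C@H](Br)C1
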